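**Retrosynthetic overview**
1. Target 21 ⇐ tricycle 18: the C9 silyl ether becomes the ketone and the exocyclic alkene moves into conjugation (last two steps).
2. Seven-membered ring ⇐ C2–C3 bond: a tertiary radical (from C–Cl) closes onto the N-aziridinyl imine of cyclobutanone 16, turning C=O into CH–C.
3. Cyclobutane and six-membered ring in one step ⇐ crossed intramolecular vinylketene–alkene [2+2] of acid 13 to bicyclo[3.1.1]heptan-6-one 16; the C5 silyloxy stereocentre steers it and is oxidised away at the end.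
4. Acid 13 ⇐ prenal: vinylogous Mukaiyama aldol (C5), SeO2 oxidation, chiral boron aldol with 3-chloro-3-methylbutan-2-one (C8), anti reduction (C10), esterification.
5. Ring order: four- and six-membered rings together (step 9), then the seven-membered ring (step 11).

Assumption: the antipodes of two chiral controllers (step 2 catalyst, borane in the fallback for step 5) are written for the facial sense stated (Si face for C5 of 4, Re face for C8 of the fallback aldol product F14); if a controller shows the opposite sense, its mirror image is used. TBSO = tert-butyldimethylsilyloxy.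

**Step 1**
Reactants: 1 methyl 3-methylbut-2-enoate
Product: 2 tert-butyl[(1-methoxy-3-methylbuta-1,3-dien-1-yl)oxy]dimethylsilane
Conditions: LDA (commercial solution), THF/DMPU, −78 °C; TBSCl, −78 °C → rt
Reagents that add atoms: tert-butyldimethylsilyl chloride, CC(C)(C)[Si](C)(C)Cl
Why: γ-Deprotonation of the β,β-dimethylacrylate gives the extended enolate, which is O-silylated (silyl ketene acetal formation) to the silyloxydiene needed as vinylogous nucleophile; no stereocentre is formed.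

**Step 2**
Reactants: 2 tert-butyl[(1-methoxy-3-methylbuta-1,3-dien-1-yl)oxy]dimethylsilane; 3 3-methylbut-2-enal
Product: 4 methyl (2E,5S)-5-hydroxy-3,7-dimethylocta-2,6-dienoate
Conditions: SiCl4 (1.1 equiv), (S,S)-Denmark bisphosphoramide (2 mol %), i-Pr2NEt (10 mol %), CH2Cl2, −78 °C; aq. NaHCO3
Reagents that add atoms: none
Why: Catalytic enantioselective vinylogous Mukaiyama aldol addition (Lewis-base-activated SiCl4) occurs at the γ-carbon of 2 and 1,2 at the enal; the chiral silicon cation exposes the Si face of the aldehyde so that C5 is formed S, and the conjugated ester re-forms with E geometry.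

**Step 3**
Reactants: 4 methyl (2E,5S)-5-hydroxy-3,7-dimethylocta-2,6-dienoate
Product: 5 methyl (2E,5S)-5-(TBSO)-3,7-dimethylocta-2,6-dienoate
Conditions: TBSCl, imidazole, DMF, rt
Reagents that add atoms: tert-butyldimethylsilyl chloride, CC(C)(C)[Si](C)(C)Cl
Why: Standard silyl ether formation protects the allylic alcohol that later steers the cycloaddition; only the O–H bond reacts, so C5 is unchanged.

**Step 4**
Reactants: 5 methyl (2E,5S)-5-(TBSO)-3,7-dimethylocta-2,6-dienoate
Product: 7 methyl (2E,5S,6E)-5-(TBSO)-3,7-dimethyl-8-oxoocta-2,6-dienoate, via allylic alcohol 6 (not isolated)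
Conditions: SeO2 (0.3 equiv), t-BuOOH (3 equiv), CH2Cl2, rt; then Dess–Martin periodinane, NaHCO3, CH2Cl2, rt (crude)
Reagents that add atoms: tert-butyl hydroperoxide, CC(C)(C)OO
Why: Sharpless SeO2/t-BuOOH allylic oxidation (ene reaction then [2,3] shift) attacks only the E-methyl group of the electron-rich trisubstituted alkene (the enoate alkene is deactivated), and Dess–Martin oxidation of the crude alcohol gives the (E)-enal without touching C5.

**Step 5**
Reactants: 7 methyl (2E,5S,6E)-5-(TBSO)-3,7-dimethyl-8-oxoocta-2,6-dienoate; 8 3-chloro-3-methylbutan-2-one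
Product: 9 methyl (2E,5S,6E,8R)-5-(TBSO)-11-chloro-8-hydroxy-3,7,11-trimethyl-10-oxododeca-2,6-dienoate
Conditions: Ipc2BCl (the antipode that gives 9 as 8R), Et3N, Et2O, −78 °C; then 7, −78 → −20 °C; H2O2, pH 7 buffer, MeOH, 0 °C
Reagents that add atoms: none
Why: Paterson-type chiral boron aldol addition; ketone 8 can enolise only at its methyl group, and the isopinocampheyl ligands direct attack to the Re face of the enal through a cyclic boron transition state, setting C8 as R under reagent control.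

**Step 6**
Reactants: 9 methyl (2E,5S,6E,8R)-5-(TBSO)-11-chloro-8-hydroxy-3,7,11-trimethyl-10-oxododeca-2,6-dienoate
Product: 10 methyl (2E,5S,6E,8R,10R)-5-(TBSO)-11-chloro-8,10-dihydroxy-3,7,11-trimethyldodeca-2,6-dienoate
Conditions: Me4NBH(OAc)3, MeCN/AcOH (1:1), −30 °C
Reagents that add atoms: none
Why: Saksena–Evans reduction; the C8 hydroxyl binds boron and delivers hydride intramolecularly through a chair transition state, giving the 1,3-anti diol (C10 R).

**Step 7**
Reactants: 10 methyl (2E,5S,6E,8R,10R)-5-(TBSO)-11-chloro-8,10-dihydroxy-3,7,11-trimethyldodeca-2,6-dienoate; 11 3-methylbutanoyl chloride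
Product: 12 methyl (2E,5S,6E,8R,10R)-5-(TBSO)-11-chloro-3,7,11-trimethyl-8,10-bis(3-methylbutanoyloxy)dodeca-2,6-dienoate
Conditions: 11 (3 equiv), pyridine, DMAP (0.1 equiv), CH2Cl2, 0 °C → rt
Reagents that add atoms: none
Why: DMAP-catalysed acylation of both secondary alcohols installs the two isovalerates of the target at once; only O–H bonds react, so C8 and C10 keep their configuration, and pyridine is too weak a base to close the chlorohydrin to an epoxide.

**Step 8**
Reactants: 12 methyl (2E,5S,6E,8R,10R)-5-(TBSO)-11-chloro-3,7,11-trimethyl-8,10-bis(3-methylbutanoyloxy)dodeca-2,6-dienoate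
Product: 13 (2E,5S,6E,8R,10R)-5-(TBSO)-11-chloro-3,7,11-trimethyl-8,10-bis(3-methylbutanoyloxy)dodeca-2,6-dienoic acid
Conditions: LiI (8 equiv), EtOAc, reflux, dark; 1 M HCl work-up
Reagents that add atoms: none
Why: Nucleophilic demethylation (SN2 attack of iodide on the O-methyl group) cleaves only the methyl ester, because the secondary isovalerates, the tertiary chloride and the silyl ether are inert to SN2, and it avoids basic hydrolysis.

**Step 9**
Reactants: 13 (2E,5S,6E,8R,10R)-5-(TBSO)-11-chloro-3,7,11-trimethyl-8,10-bis(3-methylbutanoyloxy)dodeca-2,6-dienoic acid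
Product: 16 (1R,2S,5R,7R)-2-(TBSO)-7-[(1R,3R)-4-chloro-4-methyl-1,3-bis(3-methylbutanoyloxy)pentyl]-7-methyl-4-methylidenebicyclo[3.1.1]heptan-6-one, via acid chloride 14 (not isolated), via vinylketene 15 (not isolated)
Conditions: 1-chloro-N,N,2-trimethylprop-1-en-1-amine (1.2 equiv), CH2Cl2, 0 °C → rt; then slow addition to Et3N (5 equiv), PhMe (0.005 M), 110 °C
Reagents that add atoms: none
Why: Et3N removes HCl from 14 across the carbonyl and the cis 3-methyl group to give vinylketene 15, which closes by the crossed intramolecular ketene–alkene [2+2] cycloaddition known from the β-pinene and β-bergamotene syntheses (ketene C1 to the less substituted C6, C2 to the tertiary C7), so that the cyclobutanone and the six-membered ring form together; the 6E alkene puts the side chain anti and the methyl syn to the new three-carbon bridge, and A(1,3) strain between H-5 and the cis 7-methyl makes the tether reach the alkene face anti to the silyloxy group, so that 5S fixes the new centres as 1R,5R,7R.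

**Step 10**
Reactants: 16 (1R,2S,5R,7R)-2-(TBSO)-7-[(1R,3R)-4-chloro-4-methyl-1,3-bis(3-methylbutanoyloxy)pentyl]-7-methyl-4-methylidenebicyclo[3.1.1]heptan-6-one
Product: 17 N-(2-phenylaziridin-1-yl)imine of 16 at C6
Conditions: 1-amino-2-phenylaziridine (1.5 equiv), Et2O, 4 Å MS, 0 °C → rt
Reagents that add atoms: 1-amino-2-phenylaziridine, NN1CC1c1ccccc1
Why: Condensation of the strained, non-enolisable cyclobutanone with the N-amino aziridine gives the N-aziridinyl imine (hydrazone formation), a strong radical acceptor; the C=N isomers and aziridine epimers formed all converge in the next step and no ring stereocentre is touched.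

**Step 11**
Reactants: 17 N-(2-phenylaziridin-1-yl)imine of 16
Product: 18 (1R,2S,4R,6R,7R,8R,9S)-9-(TBSO)-3,3,7-trimethyl-11-methylidenetricyclo[5.4.0.0^2,8]undecane-4,6-diyl bis(3-methylbutanoate)
Conditions: Bu3SnH (1.5 equiv, syringe pump), AIBN (0.2 equiv), PhH (0.005 M), 80 °C
Reagents that add atoms: none
Why: Proposed new method: Bu3Sn• abstracts the tertiary chlorine, the tertiary radical adds 7-exo to the imine carbon from the only face the side chain can reach (anti to the C2–C4 bridge), the aminyl radical loses styrene and N2, and the cyclobutyl radical takes H from Bu3SnH on the free face, so that C6=O becomes CH–C with the ring stereochemistry of the target; the closest known reaction is the 5- and 6-exo radical cyclisation onto N-aziridinyl imines (Kim), here extended to a seven-membered ring.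

**Step 12**
Reactants: 18 (1R,2S,4R,6R,7R,8R,9S)-9-(TBSO)-3,3,7-trimethyl-11-methylidenetricyclo[5.4.0.0^2,8]undecane-4,6-diyl bis(3-methylbutanoate)
Product: 19 (1R,2S,4R,6R,7R,8R,9S)-9-hydroxy-3,3,7-trimethyl-11-methylidenetricyclo[5.4.0.0^2,8]undecane-4,6-diyl bis(3-methylbutanoate)
Conditions: HF·pyridine, pyridine, THF, 0 °C → rt
Reagents that add atoms: none
Why: Fluoride-driven Si–O cleavage removes the TBS group under buffered conditions that leave the two esters and the exocyclic alkene alone; no stereocentre changes.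

**Step 13**
Reactants: 19 (1R,2S,4R,6R,7R,8R,9S)-9-hydroxy-3,3,7-trimethyl-11-methylidenetricyclo[5.4.0.0^2,8]undecane-4,6-diyl bis(3-methylbutanoate)
Product: 21 (1R,2S,4R,6R,7R,8R)-3,3,7,11-tetramethyl-9-oxotricyclo[5.4.0.0^2,8]undec-10-ene-4,6-diyl bis(3-methylbutanoate), via exo-methylene ketone 20 (not isolated)
Conditions: Dess–Martin periodinane, NaHCO3, CH2Cl2, rt; then DBU (0.3 equiv), rt
Reagents that add atoms: none
Why: Dess–Martin oxidation turns the relay alcohol into the C9 ketone, and DBU moves the β,γ-alkene of 20 into conjugation through the dienolate (base-mediated alkene isomerisation) to give the trisubstituted enone; the bridgehead C8 cannot enolise, so nothing epimerises.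

**Compound list**
1 | methyl 3-methylbut-2-enoate | COC(=O)C=C(C)C | starting material
2 | tert-butyl[(1-methoxy-3-methylbuta-1,3-dien-1-yl)oxy]dimethylsilane (E/Z mixture at the ketene acetal, no stereocentre) | COC(=CC(C)=C)O[Si](C)(C)C(C)(C)C | intermediate
3 | 3-methylbut-2-enal (prenal) | CC(C)=CC=O | starting material
4 | methyl (2E,5S)-5-hydroxy-3,7-dimethylocta-2,6-dienoate | COC(=O)/C=C(\C)C[C@H](O)C=C(C)C | intermediate
5 | methyl (2E,5S)-5-(tert-butyldimethylsilyloxy)-3,7-dimethylocta-2,6-dienoate | COC(=O)/C=C(\C)C[C@H](O[Si](C)(C)C(C)(C)C)C=C(C)C | intermediate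
6 | methyl (2E,5S,6E)-5-(tert-butyldimethylsilyloxy)-8-hydroxy-3,7-dimethylocta-2,6-dienoate | COC(=O)/C=C(\C)C[C@H](O[Si](C)(C)C(C)(C)C)/C=C(\C)CO | intermediate
7 | methyl (2E,5S,6E)-5-(tert-butyldimethylsilyloxy)-3,7-dimethyl-8-oxoocta-2,6-dienoate | COC(=O)/C=C(\C)C[C@H](O[Si](C)(C)C(C)(C)C)/C=C(\C)C=O | intermediate
8 | 3-chloro-3-methylbutan-2-one | CC(=O)C(C)(C)Cl | starting material
9 | methyl (2E,5S,6E,8R)-5-(tert-butyldimethylsilyloxy)-11-chloro-8-hydroxy-3,7,11-trimethyl-10-oxododeca-2,6-dienoate | COC(=O)/C=C(\C)C[C@H](O[Si](C)(C)C(C)(C)C)/C=C(\C)[C@H](O)CC(=O)C(C)(C)Cl | intermediate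
10 | methyl (2E,5S,6E,8R,10R)-5-(tert-butyldimethylsilyloxy)-11-chloro-8,10-dihydroxy-3,7,11-trimethyldodeca-2,6-dienoate | COC(=O)/C=C(\C)C[C@H](O[Si](C)(C)C(C)(C)C)/C=C(\C)[C@H](O)C[C@@H](O)C(C)(C)Cl | intermediate
11 | 3-methylbutanoyl chloride (isovaleryl chloride) | CC(C)CC(Cl)=O | starting material
12 | methyl (2E,5S,6E,8R,10R)-5-(tert-butyldimethylsilyloxy)-11-chloro-3,7,11-trimethyl-8,10-bis(3-methylbutanoyloxy)dodeca-2,6-dienoate | COC(=O)/C=C(\C)C[C@H](O[Si](C)(C)C(C)(C)C)/C=C(\C)[C@H](OC(=O)CC(C)C)C[C@@H](OC(=O)CC(C)C)C(C)(C)Cl | intermediate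
13 | (2E,5S,6E,8R,10R)-5-(tert-butyldimethylsilyloxy)-11-chloro-3,7,11-trimethyl-8,10-bis(3-methylbutanoyloxy)dodeca-2,6-dienoic acid | OC(=O)/C=C(\C)C[C@H](O[Si](C)(C)C(C)(C)C)/C=C(\C)[C@H](OC(=O)CC(C)C)C[C@@H](OC(=O)CC(C)C)C(C)(C)Cl | intermediate
14 | (2E,5S,6E,8R,10R)-5-(tert-butyldimethylsilyloxy)-11-chloro-3,7,11-trimethyl-8,10-bis(3-methylbutanoyloxy)dodeca-2,6-dienoyl chloride | ClC(=O)/C=C(\C)C[C@H](O[Si](C)(C)C(C)(C)C)/C=C(\C)[C@H](OC(=O)CC(C)C)C[C@@H](OC(=O)CC(C)C)C(C)(C)Cl | intermediate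
15 | (5S,6E,8R,10R)-5-(tert-butyldimethylsilyloxy)-11-chloro-7,11-dimethyl-3-methylidene-8,10-bis(3-methylbutanoyloxy)dodeca-1,6-dien-1-one (vinylketene) | O=C=CC(=C)C[C@H](O[Si](C)(C)C(C)(C)C)/C=C(\C)[C@H](OC(=O)CC(C)C)C[C@@H](OC(=O)CC(C)C)C(C)(C)Cl | intermediate
16 | (1R,2S,5R,7R)-2-(tert-butyldimethylsilyloxy)-7-[(1R,3R)-4-chloro-4-methyl-1,3-bis(3-methylbutanoyloxy)pentyl]-7-methyl-4-methylidenebicyclo[3.1.1]heptan-6-one (side chain anti and 7-methyl syn to the C2–C4 bridge; silyloxy group on the side of the carbonyl bridge) | O=C1[C@H]2[C@@H](O[Si](C)(C)C(C)(C)C)CC(=C)[C@@H]1[C@@]2(C)[C@H](OC(=O)CC(C)C)C[C@@H](OC(=O)CC(C)C)C(C)(C)Cl | intermediate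
17 | 16 with C6=O replaced by C6=N–N(2-phenylaziridin-1-yl) (mixture of C=N isomers and aziridine epimers; ring and side-chain centres as in 16) | c1ccccc1C2CN2N=C3[C@H]4[C@@H](O[Si](C)(C)C(C)(C)C)CC(=C)[C@@H]3[C@@]4(C)[C@H](OC(=O)CC(C)C)C[C@@H](OC(=O)CC(C)C)C(C)(C)Cl | intermediate
18 | (1R,2S,4R,6R,7R,8R,9S)-9-(tert-butyldimethylsilyloxy)-3,3,7-trimethyl-11-methylidenetricyclo[5.4.0.0^2,8]undecane-4,6-diyl bis(3-methylbutanoate) | C=C1C[C@H](O[Si](C)(C)C(C)(C)C)[C@@H]2[C@@H]3[C@H]1[C@@]2(C)[C@H](OC(=O)CC(C)C)C[C@@H](OC(=O)CC(C)C)C3(C)C | intermediate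
19 | (1R,2S,4R,6R,7R,8R,9S)-9-hydroxy-3,3,7-trimethyl-11-methylidenetricyclo[5.4.0.0^2,8]undecane-4,6-diyl bis(3-methylbutanoate) | C=C1C[C@H](O)[C@@H]2[C@@H]3[C@H]1[C@@]2(C)[C@H](OC(=O)CC(C)C)C[C@@H](OC(=O)CC(C)C)C3(C)C | intermediate
20 | (1R,2S,4R,6R,7R,8R)-3,3,7-trimethyl-11-methylidene-9-oxotricyclo[5.4.0.0^2,8]undecane-4,6-diyl bis(3-methylbutanoate) | C=C1CC(=O)[C@@H]2[C@@H]3[C@H]1[C@@]2(C)[C@H](OC(=O)CC(C)C)C[C@@H](OC(=O)CC(C)C)C3(C)C | intermediate
21 | (1R,2S,4R,6R,7R,8R)-3,3,7,11-tetramethyl-9-oxotricyclo[5.4.0.0^2,8]undec-10-ene-4,6-diyl bis(3-methylbutanoate) | CC1=CC(=O)[C@@H]2[C@@H]3[C@H]1[C@@]2(C)[C@H](OC(=O)CC(C)C)C[C@@H](OC(=O)CC(C)C)C3(C)C | target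

**Totals**
Total step count: 13.
Longest linear sequence: 13 steps (1 → 21; compounds 3, 8 and 11 enter at steps 2, 5 and 7).

**Three steps most likely to fail**

Step 9 (ketene [2+2]). The alkene is flanked by two oxygen-bearing carbons and may be too poor a nucleophile for the neutral ketene, which can then dimerise; the facial selectivity rests on A(1,3) strain alone. Any endocyclic alkene isomer formed beside 16 converges in step 13. Fallback: use the far more electrophilic keteniminium ion (Ghosez) for the same ring pair. It sets out from 13: acid chloride 14 is quenched with pyrrolidine to give the pyrrolidine amide F1; Tf2O and 2,4,6-collidine in 1,2-dichloroethane at 80 °C convert it into the vinylketeniminium triflate F2, which cyclises [2+2] to the cyclobutaniminium triflate F3; aqueous NaHCO3 hydrolyses the iminium ion, and the route is rejoined at 16.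

Step 11 (radical closure of the seven-membered ring). Chlorine abstraction from a tertiary chloride is slow, the tertiary radical may be reduced before the 7-exo closure, and tin radicals may attack the ring methylidene group. Fallback: close the ring by two-electron chemistry instead. It sets out from 9: TESCl and imidazole give the C8 triethylsilyl ether F4, and LiI in EtOAc gives the acid F5. The conditions of step 9 then give the acid chloride F6, the vinylketene F7 and, by the same [2+2], the bicyclic chloro diketone F8. SmI2 (THF, −78 °C) reduces the α-chloro ketone to a samarium enolate that adds to the cyclobutanone from the tethered face (intramolecular Reformatsky), and methyl chlorooxoacetate traps the tertiary alkoxide as the tricyclic methyl oxalate F9. Bu3SnH/AIBN in toluene at 110 °C (Dolan–MacMillan deoxygenation) gives the tricyclic ketone F10. HF·pyridine at 0 °C removes only the TES group to give the β-hydroxy ketone F11, Me4NBH(OAc)3 gives the anti diol F12, and acylation with 11 (pyridine, DMAP) rejoins the route at 18.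

Step 5 (aldol with the α-chloro ketone). The boron enolate of 8 is a 2-oxyallyl chloride and may ionise or enter Favorskii pathways, and methyl-ketone boron aldols give only moderate enantioselectivity. Fallback: carry the chloride in latent form and add it late. It sets out from 7: a (−)-Ipc2BCl/Et3N boron aldol with 3-methylbut-3-en-2-one F13 gives the β-hydroxy enone F14; Saksena–Evans reduction gives the anti diol F15 and acylation with 11 gives the isopropenyl bis-ester F16; Markovnikov hydrochlorination by cobalt-hydride hydrogen-atom transfer (Co(salen) catalyst, PhSiH3, TsCl, EtOH), which acts on the 1,1-disubstituted alkene only, rejoins the route at 12.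

**Further compounds**
F1 | step 9 | 1-[(2E,5S,6E,8R,10R)-5-(tert-butyldimethylsilyloxy)-11-chloro-3,7,11-trimethyl-8,10-bis(3-methylbutanoyloxy)dodeca-2,6-dienoyl]pyrrolidine | O=C(N1CCCC1)/C=C(\C)C[C@H](O[Si](C)(C)C(C)(C)C)/C=C(\C)[C@H](OC(=O)CC(C)C)C[C@@H](OC(=O)CC(C)C)C(C)(C)Cl
F2 | step 9 | vinylketeniminium triflate from F1 (N-pyrrolidinium ylidene analogue of 15) | C=C(C=C=[N+]1CCCC1)C[C@H](O[Si](C)(C)C(C)(C)C)/C=C(\C)[C@H](OC(=O)CC(C)C)C[C@@H](OC(=O)CC(C)C)C(C)(C)Cl.[O-]S(=O)(=O)C(F)(F)F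
F3 | step 9 | cyclobutaniminium triflate (16 with C6=O replaced by C6=N+(CH2)4) | C5CC[N+](C5)=C1[C@H]2[C@@H](O[Si](C)(C)C(C)(C)C)CC(=C)[C@@H]1[C@@]2(C)[C@H](OC(=O)CC(C)C)C[C@@H](OC(=O)CC(C)C)C(C)(C)Cl.[O-]S(=O)(=O)C(F)(F)F
F4 | step 11 | methyl (2E,5S,6E,8R)-5-(tert-butyldimethylsilyloxy)-11-chloro-3,7,11-trimethyl-10-oxo-8-(triethylsilyloxy)dodeca-2,6-dienoate | COC(=O)/C=C(\C)C[C@H](O[Si](C)(C)C(C)(C)C)/C=C(\C)[C@H](O[Si](CC)(CC)CC)CC(=O)C(C)(C)Cl
F5 | step 11 | (2E,5S,6E,8R)-5-(tert-butyldimethylsilyloxy)-11-chloro-3,7,11-trimethyl-10-oxo-8-(triethylsilyloxy)dodeca-2,6-dienoic acid | OC(=O)/C=C(\C)C[C@H](O[Si](C)(C)C(C)(C)C)/C=C(\C)[C@H](O[Si](CC)(CC)CC)CC(=O)C(C)(C)Cl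
F6 | step 11 | acid chloride of F5 | ClC(=O)/C=C(\C)C[C@H](O[Si](C)(C)C(C)(C)C)/C=C(\C)[C@H](O[Si](CC)(CC)CC)CC(=O)C(C)(C)Cl
F7 | step 11 | vinylketene from F6 | O=C=CC(=C)C[C@H](O[Si](C)(C)C(C)(C)C)/C=C(\C)[C@H](O[Si](CC)(CC)CC)CC(=O)C(C)(C)Cl
F8 | step 11 | bicyclic chloro diketone (16 with the side chain (1R)-4-chloro-4-methyl-3-oxo-1-(triethylsilyloxy)pentyl) | O=C1[C@H]2[C@@H](O[Si](C)(C)C(C)(C)C)CC(=C)[C@@H]1[C@@]2(C)[C@H](O[Si](CC)(CC)CC)CC(=O)C(C)(C)Cl
F9 | step 11 | tricyclic methyl oxalate (tricyclo[5.4.0.0^2,8]undecane: 2-methoxyoxalyloxy, 4-oxo, 6-triethylsilyloxy, 9-TBSO, 3,3,7-trimethyl, 11-methylidene) | C=C1C[C@H](O[Si](C)(C)C(C)(C)C)[C@@H]2[C@]3(OC(=O)C(=O)OC)[C@H]1[C@@]2(C)[C@H](O[Si](CC)(CC)CC)CC(=O)C3(C)C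
F10 | step 11 | tricyclic ketone (F9 with H in place of the oxalate at C2) | C=C1C[C@H](O[Si](C)(C)C(C)(C)C)[C@@H]2[C@@H]3[C@H]1[C@@]2(C)[C@H](O[Si](CC)(CC)CC)CC(=O)C3(C)C
F11 | step 11 | tricyclic β-hydroxy ketone (F10 with free 6-OH) | C=C1C[C@H](O[Si](C)(C)C(C)(C)C)[C@@H]2[C@@H]3[C@H]1[C@@]2(C)[C@H](O)CC(=O)C3(C)C
F12 | step 11 | tricyclic anti 4,6-diol (18 with OH in place of both esters) | C=C1C[C@H](O[Si](C)(C)C(C)(C)C)[C@@H]2[C@@H]3[C@H]1[C@@]2(C)[C@H](O)C[C@@H](O)C3(C)C
F13 | step 5 | 3-methylbut-3-en-2-one | CC(=O)C(C)=C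
F14 | step 5 | methyl (2E,5S,6E,8R)-5-(tert-butyldimethylsilyloxy)-8-hydroxy-3,7,11-trimethyl-10-oxododeca-2,6,11-trienoate | COC(=O)/C=C(\C)C[C@H](O[Si](C)(C)C(C)(C)C)/C=C(\C)[C@H](O)CC(=O)C(C)=C
F15 | step 5 | methyl (2E,5S,6E,8R,10R)-5-(tert-butyldimethylsilyloxy)-8,10-dihydroxy-3,7,11-trimethyldodeca-2,6,11-trienoate | COC(=O)/C=C(\C)C[C@H](O[Si](C)(C)C(C)(C)C)/C=C(\C)[C@H](O)C[C@@H](O)C(C)=C
F16 | step 5 | methyl (2E,5S,6E,8R,10R)-5-(tert-butyldimethylsilyloxy)-3,7,11-trimethyl-8,10-bis(3-methylbutanoyloxy)dodeca-2,6,11-trienoate | COC(=O)/C=C(\C)C[C@H](O[Si](C)(C)C(C)(C)C)/C=C(\C)[C@H](OC(=O)CC(C)C)C[C@@H](OC(=O)CC(C)C)C(C)=C
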